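Each molecule of left-handed or right-handed product is one turn of the catalyst, so I counted turns.

left-handed substrate 0.80 M; solid reagent 0.960 M; free catalyst 1.8 mM; right-handed substrate 0.80 M; time 10 h

1. share of the left-handed substrate and right-handed substrate together used up at 10 h
2. left-handed product at 10 h, in percent of the left-handed substrate and right-handed substrate together charged
3. right-handed substrate at 10 h, in percent of the left-handed substrate and right-handed substrate together charged
4. right-handed product at 10 h, in percent of the left-handed substrate and right-handed substrate together charged

- free catalyst is single-handed; left-handed substrate and right-handed substrate are mirror images of each other, charged as a racemate, each of them at the stated concentration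
- a step written with two of one species runs at k times the square of its concentration and takes two of it each time
- solid reagent is a solid; its amount is given per volume of the solution
- at the start none of the solid reagent is in solution
- run time (flask): 10 h

    partner + catalyst intermediate A → free catalyst + left-handed product (k1 = 71 M⁻¹ min⁻¹)
    solid reagent ⇌ partner, rate k2*(cs2 - [partner]) while solid is left; crystals form when [partner] > cs2 (cs2 = 0.29 M, k2 = 0.0080 min⁻¹)
    free catalyst + right-handed substrate ⇌ catalyst intermediate B (K3 = 3.1 M⁻¹, k3 = 380 M⁻¹ min⁻¹)
    free catalyst + left-handed substrate ⇌ catalyst intermediate A (K4 = 0.44 M⁻¹, k4 = 2100 M⁻¹ min⁻¹)
    free catalyst → spent catalyst (k5 = 0.070 min⁻¹)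
    2 partner → homo dimer (k6 = 0.13 M⁻¹ min⁻¹)
    partner + catalyst intermediate B → free catalyst + right-handed product (k7 = 26 M⁻¹ min⁻¹)

I took both bindings as equilibria with the substrates at their charge. Free catalyst is then a share 26.1% of the working catalyst, and since it dies from that form, a catalyst lives 54.7 min. Binding takes about 0.00329 min, much shorter than that life, so the equilibrium stands. Two rates per catalyst then count: turning, and dying. The free share stands in both and cancels, so turns per catalyst are the partner concentration times the turn gain, the turns made per molar of standing partner 1280 M⁻¹.

Even at its fastest, dissolving needs 414 min to use the solid, longer than that life, so I balanced dissolving against the losses of partner and went round twice.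

Round one, dimer loss alone:

c(partner) = 0.0803 M, turns = 103, share of substrates used = 11.5%

But turnover takes partner too, with coefficient 0.0420 min⁻¹, larger than the dissolving coefficient 0.0080 min⁻¹. So I put that back in.

Round two, catalyst at full charge:

c(partner) = 0.0386 M, turns = 49.4, share of substrates used = 5.55%

A dying catalyst drains less than its full charge, so I took round two as the low side and round one as the high side.

The forecast gave 6% used, with 1.7% left-handed product, 4.3% right-handed product and 45.7% right-handed substrate, reasoning that “turnover stops early at low conversion”. Its conversion stood a little above my 5.55%.

The flask gave 5.79% used, with 1.66%, 4.13% and 45.9% in the same order, each within the forecast's margin.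

The products of the flask come to 51.5 turns per catalyst. For the neighbour flask, charged with 0.0045 M of free catalyst, more than the 1.8 mM of the first flask, round two gives c(partner) = 0.0196 M. That makes 25.1 turns and 7.06% of the substrates used. The neighbour flask gave 3.09% left-handed and 7.52% right-handed product, which is 37.7 turns per catalyst, above round two and below round one.

Its constants stand for no real mixture, and the outcome is calculated.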